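**Numbering key.** 1 7-methoxy-2,2-dimethyl-2H-chromene; 2 its 6-acetyl derivative; 3 allylboronic acid pinacol ester; 4 borate of 5 (not isolated); 5 (R) tertiary homoallylic alcohol; 6 its triethylsilyl ether; 7 (2R,4S) secondary pinacol boronate; 8 furan; 9 furan-2-yllithium; 10 furyl boronate complex; 11 2-alkylfuran; 12 methyl bromoacetate; 13 5-lithio derivative of 11; 14 zinc chloride from 13; 15 methyl furan-2-ylacetate; 16 its lithium carboxylate; 17 furan-2-ylacetic acid; 18 dilithium enediolate; 19 bis(trimethylsilyl) ketene acetal; 20 but-3-yn-2-one; 21 cycloadduct; 22 silylated benzofuran; 23 target.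

## Analysis of the target

Target 23 consists of two benzo-fused oxygen heterocycles joined by a substituted pentane chain. Chain C4 is a tertiary carbinol (methyl, hydroxyl) bonded to C6 of a 7-methoxy-2,2-dimethyl-2H-chromene, and chain C2 is a methyl-bearing methine bonded to C2 of a 5-acetyl-6-hydroxybenzofuran. The two stereocentres, (R) at the carbinol and (S) at the methine, are 1,3-related across a methylene group in an open chain, so neither can be relayed from the other through a ring and each needs its own source of control. The carbinol is benzylic to a ring with an ortho methoxy group and a para ring oxygen, so it ionises easily and dehydrates under acid. The chromene C3=C4 bond is a cis-styrene conjugated with the para methoxy group and reacts with protic acids, halonium sources, oxidants and hydrogenation catalysts; the ortho-hydroxyaryl ketone and the benzofuran are robust by comparison. The difficulty is therefore acyclic 1,3-stereocontrol that includes a fully substituted carbinol, within a functional-group set that excludes acid, hydrogenation and strong electrophiles late in the route. The strategy rests on the benzene ring of the benzofuran, which carries C4–H, C5–acetyl, C6–OH and C7–H. C7 and C6 correspond to the methylene and carboxyl carbons of a furan-2-ylacetic acid, and C4, C5 and the acetyl group to the four carbons of but-3-yn-2-one (20), so this ring can be made last, through the C3a–C4 and C5–C6 bonds, on a furan that already carries the finished chain.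

## Retrosynthetic reasoning

**23 to 22.** Only two O–Si bonds are cut. The phenol oxygen leaves the ring-forming step as a trimethylsilyl ether and the carbinol is carried as a triethylsilyl ether. Both fall to a fluoride source under basic conditions, so the free tertiary benzylic alcohol never meets acid.

**22 to 19 and 20.** The C3a–C4 and C5–C6 bonds of the benzofuran benzene ring are cut. This is preferred to opening the furan ring because it leaves a simple 2,5-disubstituted furan and a four-carbon ynone, not a tetrasubstituted benzene that would need its own synthesis. The C6 oxygen derives from the carboxyl carbon, so the ortho relationship of hydroxyl and acetyl follows from the orientation of addition. The forward reaction must join the acetal C=C bond and the furan C2–C3 bond of 19 to the alkyne of 20 in a [4+2] sense to give 21, which then loses a silanol and becomes aromatic.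

**19 to 17 to 15.** These are functional-group changes. The ketene acetal comes from acid 17 by double deprotonation (18) and O-silylation; two identical silyl groups are used so that loss of either gives the same arene. Acid 17 comes from methyl ester 15 with aqueous base.

**15 to 11 and 12.** The bond between furan C5 and the acetate methylene is cut. The free α-position of 11 is its most readily metalated C–H bond. The lithium compound 13 is passed on to zinc (14) so that the ester of 12 survives the nickel-catalysed coupling.

**11 to 7 and 8.** The bond between furan C2 and the methine carbon is cut. A secondary boronic ester hands its alkyl group to lithiated furan 9 through complex 10 with retention, so the methine configuration is decided where the C–B bond is made. Furan 8 is the simplest possible partner.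

**7 to 6 to 5.** The C–B bond is cut back to the terminal alkene of 6. Boron must go to the internal carbon, and a chiral copper catalyst, not the remote carbinol, must choose the face. The triethylsilyl ether in 6 keeps the hydroxyl away from organolithium reagents and from boron.

**5 to 2 and 3.** The bond between the carbinol carbon and the methylene is cut. Allyl is the one carbon nucleophile for which catalytic enantioselective addition to aryl methyl ketones is well developed, and its alkene is the handle for the borylation.

**2 to 1.** The aryl–acyl bond is cut. C6 of 1 is para to the ring oxygen and ortho to the methoxy group, the most activated and least hindered position for acylation.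

## Alternatives that were turned down

**Alternative 1:** Both the aryl–carbinol bond and the CH2–alkenyl bond are cut. The carbinol carbon and its methyl group come from isopropenylboronic ester A3, the aryl group from aryllithium A2, and the rest from alkenyl triflate A4, which already holds the whole benzofuran. In the forward step A2 adds to boron of A3. A chiral bisphosphine–palladium catalyst, after oxidative addition of A4, binds the alkene of the boronate complex and triggers a 1,2-shift of the aryl group from boron to carbon while the alkenyl group is delivered to the CH2 terminus, giving tertiary boronate A1.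

- For: three fragments are joined at once, the quaternary centre is set by catalyst control, and the key step belongs to a known reaction class. On convergence and precedent this alternative is stronger than the chosen strategy.
- Against: A1 still has a 1,1-disubstituted alkene where the methine must be. Its reduction would have to be diastereoselective across an open chain and chemoselective against the chromene C3=C4 and benzofuran C2=C3 bonds, and catalysts that take direction from a hydroxyl also reduce cis-styrenes. An α-substituted alkenylboronate with an ortho-substituted, electron-rich migrating aryl group is the most demanding case for the metallate shift. The dioxolane in A1 must later be removed with acid beside the ionisable carbinol, and A4 needs a multi-step synthesis of its own.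
- Comparison: the chosen strategy sets both centres through C–B bonds of defined configuration, needs neither hydrogenation nor acid, and draws the benzofuran substituents from 20 and not from a separately made fragment.

**Alternative 2:** The carbinol C–O bond is cut and held temporarily as the alkyl C–O bond of a γ-lactone. The future carbinol methyl group appears as CH2I and the lactone carbonyl carbon is the future benzofuran C2. In the forward step acid A6, whose α-methyl centre is already (S), meets an electrophilic iodine source and a chiral hydrogen-bonding catalyst. The carboxyl oxygen closes onto the aryl-bearing alkene carbon in a 5-exo mode and iodine ends on the terminal carbon, giving lactone A5.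

- For: enantioselective halolactonisation of 4-arylpent-4-enoic acids is well developed, the ring fixes the 1,3-relationship, and the relative configuration is easy to prove. On certainty of the carbinol configuration this alternative is stronger than the allylboration of 2.
- Against: the iodine electrophile must choose the 1,1-disubstituted alkene over the chromene C3=C4 bond and the activated arene. A5 is a tertiary benzylic ester of an electron-rich arene and can ionise, which would erode the new centre. After deiodination the lactone carbonyl still has to be turned into a 2-substituted 5-acetyl-6-hydroxybenzofuran by ring opening, protection and a separate benzofuran synthesis, during which the methine sits α to a carbonyl and can epimerise.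
- Comparison: the key step solves only the carbinol, and more steps would follow A5 than follow 7 in the chosen route. The chosen strategy gives up the rigid ring but exposes the chromene to a bromonium source only at −78 °C in competition with a far more nucleophilic boronate complex, and keeps the methine as an unactivated alkyl centre.

**Alternative 3:** The benzofuran C2=C3 bond is cut. In the forward step phosphonium salt A8, whose phenol oxygen ortho to the benzylic carbon carries the full chain as an ester, is deprotonated by a tertiary amine. The ylide attacks the ester carbonyl intramolecularly, and loss of the phosphorus as its oxide forms C2=C3 and closes the five-membered ring, giving A7, one desilylation from 23.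

- For: the ring closure is well established for 2-alkylbenzofurans, mild and convergent. On precedent for the ring-forming step this alternative is clearly stronger.
- Against: all the stereochemistry is moved into the acyl fragment, a 4-aryl-4-silyloxy-2-methylpentanoic acid, which is as hard to make as 19 and lactonises when the hydroxyl is free. In A8 the methine is α to an aryl ester carbonyl; activation of the acid (ketene formation) and exposure to amine and ylide at elevated temperature threaten it with epimerisation. The phosphonium partner needs regioselective work on a polysubstituted benzene whose acetyl group can also react with the ylide.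
- Comparison: the route would be as long or longer with the stereochemical problem unsolved. The chosen strategy attaches the methine to the heteroaromatic ring by a stereospecific boron-to-carbon shift with no carbonyl nearby, and pays for this with a ring-forming step that has no direct precedent.

Key step: step 9

Assumption: the sense of induction of the chiral ligand in step 4 is inferred from simple 1-alkenes; if that step delivers the opposite configuration, the enantiomeric ligand is used and nothing else changes. In step 2 the sense of induction is not assigned in advance.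

## Route

Step 1
Reactants: 1 7-methoxy-2,2-dimethyl-2H-chromene
Product: 2 1-(7-methoxy-2,2-dimethyl-2H-chromen-6-yl)ethan-1-one
Conditions: AcCl (1.1 equiv), SnCl4 (1.1 equiv), CH2Cl2, −78 °C; cold aq. NaHCO3 quench
Reagents that add atoms: acetyl chloride, CC(=O)Cl
Why: Friedel–Crafts acylation; C6 is para to the ring oxygen and ortho to the methoxy group and is less hindered than C8 between the two oxygens. The preformed acylium complex should acylate this doubly activated arene at −78 °C, where addition of HCl to the C3=C4 bond and cationic oligomerisation are slow.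

Step 2
Reactants: 2 1-(7-methoxy-2,2-dimethyl-2H-chromen-6-yl)ethan-1-one; 3 allylboronic acid pinacol ester
Product: 5 (2R)-2-(7-methoxy-2,2-dimethyl-2H-chromen-6-yl)pent-4-en-2-ol, via pinacol borate 4 (not isolated)
Conditions: CuF2·2H2O (3 mol %), iPr-DuPHOS (6 mol %) of the handedness that delivers 5, La(OiPr)3 (4.5 mol %), DMF, −40 °C; aq. NH4Cl
Reagents that add atoms: none
Why: Catalytic enantioselective allylboration of a ketone: the phosphine reduces CuF2 to the monovalent copper fluoride complex, fluoride and La(OiPr)3 promote allyl transfer from boron to copper, and the chiral allylcopper adds to one carbonyl face through a six-membered transition state, which sets the (R) carbinol. The copper alkoxide is turned over by 3 to borate 4, which is hydrolysed on work-up; any minor enantiomer becomes a separable diastereomer after step 4.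

Step 3
Reactants: 5 (2R)-2-(7-methoxy-2,2-dimethyl-2H-chromen-6-yl)pent-4-en-2-ol
Product: 6 triethyl{[(2R)-2-(7-methoxy-2,2-dimethyl-2H-chromen-6-yl)pent-4-en-2-yl]oxy}silane
Conditions: Et3SiOTf (1.2 equiv), 2,6-lutidine (2 equiv), CH2Cl2, −78 °C; MeOH then aq. NaHCO3 at −78 °C
Reagents that add atoms: triethylsilyl trifluoromethanesulfonate, CC[Si](CC)(CC)OS(=O)(=O)C(F)(F)F
Why: Silylation of a hindered tertiary alcohol with a silyl triflate and a hindered pyridine base; the free hydroxyl would be deprotonated in steps 5 and 6 and could bind boron. The base and the low temperature keep the medium free of acid that would ionise the benzylic carbinol.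

Step 4
Reactants: 6 triethyl{[(2R)-2-(7-methoxy-2,2-dimethyl-2H-chromen-6-yl)pent-4-en-2-yl]oxy}silane
Product: 7 triethyl{[(2R,4S)-2-(7-methoxy-2,2-dimethyl-2H-chromen-6-yl)-4-(4,4,5,5-tetramethyl-1,3,2-dioxaborolan-2-yl)pentan-2-yl]oxy}silane
Conditions: B2pin2 (1.1 equiv), MeOH (2 equiv), CuCl (5 mol %), bulky C2-symmetric chiral NHC precursor of the ANIPE type (5.5 mol %), NaOtBu (20 mol %), THF, rt
Reagents that add atoms: bis(pinacolato)diboron, CC1(C)OB(OC1(C)C)B1OC(C)(C)C(C)(C)O1
Why: Copper-catalysed Markovnikov protoboration of an α-olefin: the NHC-bound boryl-copper adds across the terminal alkene with boron on the internal carbon, the bulky ligand enforces this regiochemistry and the facial choice that sets the (S) C–B centre by catalyst control, and methanol protonates the primary alkylcopper. The chromene alkene is electron-rich and flanked by the gem-dimethyl carbon, so its borylcupration should be much slower.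

Step 5
Reactants: 7 triethyl{[(2R,4S)-2-(7-methoxy-2,2-dimethyl-2H-chromen-6-yl)-4-(4,4,5,5-tetramethyl-1,3,2-dioxaborolan-2-yl)pentan-2-yl]oxy}silane; 8 furan
Product: 11 triethyl{[(2R,4S)-4-(furan-2-yl)-2-(7-methoxy-2,2-dimethyl-2H-chromen-6-yl)pentan-2-yl]oxy}silane, via furan-2-yllithium 9 (not isolated), via lithium furyl boronate complex 10 (not isolated)
Conditions: 8 (1.3 equiv), n-BuLi (1.2 equiv), THF, −78 °C → rt; 7, −78 °C; N-bromosuccinimide (1.2 equiv), THF, −78 °C; aq. Na2S2O3
Reagents that add atoms: none
Why: Stereospecific coupling of a secondary boronic ester with an electron-rich heteroaryllithium: 9 adds to boron to give 10, bromination at furan C5 triggers 1,2-migration of the alkyl group to C2 with retention at the migrating carbon, and loss of bromide and boron restores the furan, so the (S) methine is carried over from 7. The anionic complex 10 is far more nucleophilic than the chromene alkene and should consume the bromine source at −78 °C before the alkene reacts.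

Step 6
Reactants: 11 triethyl{[(2R,4S)-4-(furan-2-yl)-2-(7-methoxy-2,2-dimethyl-2H-chromen-6-yl)pentan-2-yl]oxy}silane; 12 methyl bromoacetate
Product: 15 methyl 2-{5-[(2S,4R)-4-(7-methoxy-2,2-dimethyl-2H-chromen-6-yl)-4-(triethylsilyloxy)pentan-2-yl]furan-2-yl}acetate, via 5-lithiofuran 13 (not isolated), via furylzinc chloride 14 (not isolated)
Conditions: n-BuLi (1.1 equiv), THF, −78 → −20 °C; ZnCl2 (1.2 equiv), −20 °C → rt; 12 (1.3 equiv), Ni(acac)2 (5 mol %), PPh3 (5 mol %), THF, rt
Reagents that add atoms: none
Why: α-Lithiation of a 2-alkylfuran at its only free α-position, which at low temperature should be faster than metalation of the arene C8–H, then transmetalation to zinc and nickel-catalysed cross-coupling of the arylzinc chloride with an α-bromo ester (Negishi-type). The zinc reagent tolerates the ester that the lithium reagent would attack.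

Step 7
Reactants: 15 methyl 2-{5-[(2S,4R)-4-(7-methoxy-2,2-dimethyl-2H-chromen-6-yl)-4-(triethylsilyloxy)pentan-2-yl]furan-2-yl}acetate
Product: 17 2-{5-[(2S,4R)-4-(7-methoxy-2,2-dimethyl-2H-chromen-6-yl)-4-(triethylsilyloxy)pentan-2-yl]furan-2-yl}acetic acid, via lithium carboxylate 16 (not isolated)
Conditions: LiOH·H2O (3 equiv), THF/MeOH/H2O, rt; AcOH to pH 5, 0 °C
Reagents that add atoms: lithium hydroxide, [Li+].[OH-]
Why: Ester saponification by acyl–oxygen cleavage; the silyl ether, chromene and furan are stable to hydroxide. Acidification only to pH 5 in the cold keeps the ionisable benzylic ether intact.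

Step 8
Reactants: 17 2-{5-[(2S,4R)-4-(7-methoxy-2,2-dimethyl-2H-chromen-6-yl)-4-(triethylsilyloxy)pentan-2-yl]furan-2-yl}acetic acid
Product: 19 2-{5-[(2S,4R)-4-(7-methoxy-2,2-dimethyl-2H-chromen-6-yl)-4-(triethylsilyloxy)pentan-2-yl]furan-2-yl}-1,1-bis(trimethylsilyloxy)ethene, via dilithium enediolate 18 (not isolated)
Conditions: LiN(iPr)2 (2.2 equiv), THF, −78 → 0 °C; Me3SiCl (2.5 equiv), −78 °C → rt; pentane, filtration under argon, used crude
Reagents that add atoms: chlorotrimethylsilane, C[Si](C)(C)Cl
Why: Double deprotonation of an arylacetic acid to its enediolate and silylation on both oxygens gives the bis(silyl) ketene acetal. Two identical silyl groups are used so that loss of either in step 9 leads to the same product.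

Step 9
Reactants: 19 2-{5-[(2S,4R)-4-(7-methoxy-2,2-dimethyl-2H-chromen-6-yl)-4-(triethylsilyloxy)pentan-2-yl]furan-2-yl}-1,1-bis(trimethylsilyloxy)ethene; 20 but-3-yn-2-one
Product: 22 1-{2-[(2S,4R)-4-(7-methoxy-2,2-dimethyl-2H-chromen-6-yl)-4-(triethylsilyloxy)pentan-2-yl]-6-(trimethylsilyloxy)-1-benzofuran-5-yl}ethan-1-one, via dihydrobenzofuran cycloadduct 21 (not isolated)
Conditions: 20 (2 equiv), toluene, 0 °C → 60 °C, argon; volatiles removed, crude 22 used directly
Reagents that add atoms: none
Why: Proposed new method: The exocyclic acetal C=C bond and the furan C2–C3 bond of 19 form a 1,1-bis(silyloxy)diene whose remote terminus, furan C3, is made nucleophilic by both silyloxy groups and by the ring oxygen, while the terminal alkyne carbon of 20 is the electrophilic β-position of an ynone. Bonding of furan C3 to that carbon (C3a–C4) and of the acetal carbon to the acyl-bearing alkyne carbon (C5–C6), in one asynchronous [4+2] event or through a zwitterion that collapses, closes the six-membered carbocycle by cycloaddition and gives 21. In 21 the hydrogen on C3a is vinylogously α to the acetyl group and one silyloxy group on C6 is a leaving group, so 1,4-elimination of Me3SiOH should follow and make the ring aromatic, leaving OSiMe3 on C6 beside the acetyl group on C5. The closest known reactions are Diels–Alder additions of 2-vinylfurans to acetylenic dienophiles across the furan 2,3-bond and arene-forming cycloadditions of 1,1-dioxygenated dienes with ynones; a furan-2-ylketene acetal has not been used in this way. No lasting stereocentre is formed, since C3a is stereogenic only in 21 and becomes planar, and the two chain stereocentres are remote and untouched under neutral conditions. The step needs regioselectivity (acetyl next to the oxygenated carbon) and periselectivity (reaction at the outer diene, not across furan C2 and C5 and not by Michael addition of the acetate carbon alone). The first should follow from the matched polarisation of donor diene and acceptor alkyne; the second from the branched chain on furan C5, which hinders the inner diene, and from the small aromatic stabilisation of furan, which is regained in the benzofuran.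

Step 10
Reactants: 22 1-{2-[(2S,4R)-4-(7-methoxy-2,2-dimethyl-2H-chromen-6-yl)-4-(triethylsilyloxy)pentan-2-yl]-6-(trimethylsilyloxy)-1-benzofuran-5-yl}ethan-1-one
Product: 23 1-{6-hydroxy-2-[(2S,4R)-4-hydroxy-4-(7-methoxy-2,2-dimethyl-2H-chromen-6-yl)pentan-2-yl]-1-benzofuran-5-yl}ethan-1-one
Conditions: Bu4NF (3 equiv), THF, 0 °C → rt
Reagents that add atoms: none
Why: Fluoride cleaves both Si–O bonds, the aryl trimethylsilyl ether at once and the tertiary triethylsilyl ether more slowly. The basic medium spares the tertiary benzylic alcohol, which would dehydrate under acid.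

## Compound list

1 | 7-methoxy-2,2-dimethyl-2H-chromene | COc1ccc2C=CC(C)(C)Oc2c1 | starting material
2 | 1-(7-methoxy-2,2-dimethyl-2H-chromen-6-yl)ethan-1-one | COc1cc2OC(C)(C)C=Cc2cc1C(C)=O | intermediate
3 | allylboronic acid pinacol ester | C=CCB1OC(C)(C)C(C)(C)O1 | starting material
4 | 2-{[(2R)-2-(7-methoxy-2,2-dimethyl-2H-chromen-6-yl)pent-4-en-2-yl]oxy}-4,4,5,5-tetramethyl-1,3,2-dioxaborolane | COc1cc2OC(C)(C)C=Cc2cc1[C@](C)(OB1OC(C)(C)C(C)(C)O1)CC=C | intermediate
5 | (2R)-2-(7-methoxy-2,2-dimethyl-2H-chromen-6-yl)pent-4-en-2-ol | COc1cc2OC(C)(C)C=Cc2cc1[C@](C)(O)CC=C | intermediate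
6 | triethyl{[(2R)-2-(7-methoxy-2,2-dimethyl-2H-chromen-6-yl)pent-4-en-2-yl]oxy}silane | COc1cc2OC(C)(C)C=Cc2cc1[C@](C)(O[Si](CC)(CC)CC)CC=C | intermediate
7 | triethyl{[(2R,4S)-2-(7-methoxy-2,2-dimethyl-2H-chromen-6-yl)-4-(4,4,5,5-tetramethyl-1,3,2-dioxaborolan-2-yl)pentan-2-yl]oxy}silane | COc1cc2OC(C)(C)C=Cc2cc1[C@](C)(O[Si](CC)(CC)CC)C[C@H](C)B1OC(C)(C)C(C)(C)O1 | intermediate
8 | furan | c1ccoc1 | starting material
9 | furan-2-yllithium | [Li]c1ccco1 | intermediate
10 | lithium furan-2-yl boronate complex of 7 | [Li+].COc1cc2OC(C)(C)C=Cc2cc1[C@](C)(O[Si](CC)(CC)CC)C[C@H](C)[B-]1(c2ccco2)OC(C)(C)C(C)(C)O1 | intermediate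
11 | triethyl{[(2R,4S)-4-(furan-2-yl)-2-(7-methoxy-2,2-dimethyl-2H-chromen-6-yl)pentan-2-yl]oxy}silane | COc1cc2OC(C)(C)C=Cc2cc1[C@](C)(O[Si](CC)(CC)CC)C[C@H](C)c1ccco1 | intermediate
12 | methyl bromoacetate | COC(=O)CBr | starting material
13 | {5-[(2S,4R)-4-(7-methoxy-2,2-dimethyl-2H-chromen-6-yl)-4-(triethylsilyloxy)pentan-2-yl]furan-2-yl}lithium | COc1cc2OC(C)(C)C=Cc2cc1[C@](C)(O[Si](CC)(CC)CC)C[C@H](C)c1ccc([Li])o1 | intermediate
14 | chloro{5-[(2S,4R)-4-(7-methoxy-2,2-dimethyl-2H-chromen-6-yl)-4-(triethylsilyloxy)pentan-2-yl]furan-2-yl}zinc | COc1cc2OC(C)(C)C=Cc2cc1[C@](C)(O[Si](CC)(CC)CC)C[C@H](C)c1ccc([Zn]Cl)o1 | intermediate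
15 | methyl 2-{5-[(2S,4R)-4-(7-methoxy-2,2-dimethyl-2H-chromen-6-yl)-4-(triethylsilyloxy)pentan-2-yl]furan-2-yl}acetate | COc1cc2OC(C)(C)C=Cc2cc1[C@](C)(O[Si](CC)(CC)CC)C[C@H](C)c1ccc(CC(=O)OC)o1 | intermediate
16 | lithium 2-{5-[(2S,4R)-4-(7-methoxy-2,2-dimethyl-2H-chromen-6-yl)-4-(triethylsilyloxy)pentan-2-yl]furan-2-yl}acetate | [Li+].COc1cc2OC(C)(C)C=Cc2cc1[C@](C)(O[Si](CC)(CC)CC)C[C@H](C)c1ccc(CC(=O)[O-])o1 | intermediate
17 | 2-{5-[(2S,4R)-4-(7-methoxy-2,2-dimethyl-2H-chromen-6-yl)-4-(triethylsilyloxy)pentan-2-yl]furan-2-yl}acetic acid | COc1cc2OC(C)(C)C=Cc2cc1[C@](C)(O[Si](CC)(CC)CC)C[C@H](C)c1ccc(CC(O)=O)o1 | intermediate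
18 | dilithium 2-{5-[(2S,4R)-4-(7-methoxy-2,2-dimethyl-2H-chromen-6-yl)-4-(triethylsilyloxy)pentan-2-yl]furan-2-yl}ethene-1,1-diolate | COc1cc2OC(C)(C)C=Cc2cc1[C@](C)(O[Si](CC)(CC)CC)C[C@H](C)c1ccc(C=C(O[Li])O[Li])o1 | intermediate
19 | 2-{5-[(2S,4R)-4-(7-methoxy-2,2-dimethyl-2H-chromen-6-yl)-4-(triethylsilyloxy)pentan-2-yl]furan-2-yl}-1,1-bis(trimethylsilyloxy)ethene | COc1cc2OC(C)(C)C=Cc2cc1[C@](C)(O[Si](CC)(CC)CC)C[C@H](C)c1ccc(C=C(O[Si](C)(C)C)O[Si](C)(C)C)o1 | intermediate
20 | but-3-yn-2-one | CC(=O)C#C | starting material
21 | 1-{2-[(2S,4R)-4-(7-methoxy-2,2-dimethyl-2H-chromen-6-yl)-4-(triethylsilyloxy)pentan-2-yl]-6,6-bis(trimethylsilyloxy)-3a,6-dihydro-1-benzofuran-5-yl}ethan-1-one (C3a not assigned) | COc1cc2OC(C)(C)C=Cc2cc1[C@](C)(O[Si](CC)(CC)CC)C[C@H](C)C1=CC2C=C(C(C)=O)C(O[Si](C)(C)C)(O[Si](C)(C)C)C=C2O1 | intermediate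
22 | 1-{2-[(2S,4R)-4-(7-methoxy-2,2-dimethyl-2H-chromen-6-yl)-4-(triethylsilyloxy)pentan-2-yl]-6-(trimethylsilyloxy)-1-benzofuran-5-yl}ethan-1-one | COc1cc2OC(C)(C)C=Cc2cc1[C@](C)(O[Si](CC)(CC)CC)C[C@H](C)c1cc2cc(C(C)=O)c(O[Si](C)(C)C)cc2o1 | intermediate
23 | 1-{6-hydroxy-2-[(2S,4R)-4-hydroxy-4-(7-methoxy-2,2-dimethyl-2H-chromen-6-yl)pentan-2-yl]-1-benzofuran-5-yl}ethan-1-one | COc1cc2c(cc1[C@](C)(O)C[C@H](C)c1cc3cc(C(C)=O)c(O)cc3o1)C=CC(C)(C)O2 | target

## Step count and least certain steps

Total: 10 steps. Longest linear sequence: 10 steps (1 to 23); 3, 8, 12 and 20 are commercial.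

**Step 9 (key step, proposed new method).** The most likely failure is bond formation that starts at the acetate carbon and not at furan C3. Michael addition followed by silyl transfer would then give an open-chain adduct, or closure to a cyclobutene and ring opening would lead to the 4-oxygenated isomer. Cycloaddition across furan C2 and C5 and polymerisation of the ynone are lesser risks. The fallback uses known chemistry, sets out from boronate 7 and comes back at target 23. Boronate 7 is treated with α-lithiated vinyl N,N-diisopropylcarbamate and then with I2 and NaOMe (Zweifel-type alkenylation, retention at the migrating carbon) to give enol carbamate F1. LiN(iPr)2 eliminates the carbamate and gives terminal alkyne F2. Iodination of 2,4-dihydroxyacetophenone with ICl gives 1-(2,4-dihydroxy-5-iodophenyl)ethan-1-one F3. Sonogashira coupling of F2 with F3 (Pd(PPh3)2Cl2, CuI, Et3N, DMF, 60 °C) with in situ cyclisation of the ortho hydroxyl onto the alkyne gives benzofuran triethylsilyl ether F4. Bu4NF then gives 23.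

**Step 4.** The most likely failure is erosion of the branched selectivity, because the internal carbon is flanked by a neopentyl-type methylene, together with incomplete catalyst control over the new C–B centre. Borylcupration of the chromene alkene is a lesser risk. The fallback assembles the chain by lithiation–borylation; it sets out from ketone 2 and comes back at furan 11. Asymmetric transfer hydrogenation of 2 (RuCl(p-cymene)[(S,S)-TsDPEN], HCO2H/Et3N) gives (S)-alcohol F5, which is converted with N,N-diisopropylcarbamoyl chloride into carbamate F6. Separately, Wittig methylenation of 2-acetylfuran gives 2-isopropenylfuran F7, and enantioselective hydroboration with HBpin under a chiral copper hydride catalyst (CuCl, DTBM-SEGPHOS, KOtBu) gives primary boronate F8. F6 is lithiated with s-BuLi (Et2O, −78 °C) and F8 is added; 1,2-migration on warming gives tertiary boronate F9. NaOH/H2O2 gives tertiary alcohol F10, and Et3SiOTf/2,6-lutidine gives 11. The methine then comes from the hydroboration of F7 and the carbinol from the reduction of 2.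

**Step 2.** The most likely failure is low conversion or low enantioselectivity, because the ketone is a poor electrophile (two donor oxygens) and its ortho methoxy group offers a second binding site to the catalyst. The fallback sets out from ketone 2 and comes back at alcohol 5. Alcohol F5 and carbamate F6 are made as above. F6 is lithiated with s-BuLi and treated with allylboronate 3, and 1,2-migration gives tertiary allyl boronate F11 (MgBr2 in MeOH is added before warming if the boronate complex reverts). NaOH/H2O2 then gives 5, with the carbinol configuration derived from the secondary alcohol.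

**Step 6.** The most likely failure is in the nickel-catalysed coupling: reduction or homocoupling of 12 and protonation of 14 in place of C–C bond formation. The site of lithiation is checked beforehand by a D2O quench. The fallback reverses the polarity of the coupling; it sets out from furan 11 and comes back at ester 15. Lithio compound 13 is quenched with 1,2-dibromotetrachloroethane to give bromofuran F12, which is coupled with the Reformatsky reagent BrZnCH2CO2Me under Pd(dba)2/Q-Phos in THF at rt to give 15.

**Step 1.** The most likely failure is acid-induced addition to or oligomerisation of the chromene C3=C4 bond, or acylation at C3 of that alkene. The fallback removes the alkene before the acylation and restores it afterwards; it sets out from chromene 1 and comes back at ketone 2. Hydrogenation of 1 (H2, Pd/C, EtOAc) gives chroman F13, Friedel–Crafts acetylation (AcCl, AlCl3, CH2Cl2, 0 °C) gives acetylchroman F14, and dehydrogenation with DDQ in refluxing dioxane gives 2.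

## Further compounds

F1 | step 9 | (3S,5R)-5-(7-methoxy-2,2-dimethyl-2H-chromen-6-yl)-3-methyl-5-(triethylsilyloxy)hex-1-en-2-yl N,N-diisopropylcarbamate | COc1cc2OC(C)(C)C=Cc2cc1[C@](C)(O[Si](CC)(CC)CC)C[C@H](C)C(=C)OC(=O)N(C(C)C)C(C)C
F2 | step 9 | triethyl{[(2R,4S)-2-(7-methoxy-2,2-dimethyl-2H-chromen-6-yl)-4-methylhex-5-yn-2-yl]oxy}silane | COc1cc2OC(C)(C)C=Cc2cc1[C@](C)(O[Si](CC)(CC)CC)C[C@H](C)C#C
F3 | step 9 | 1-(2,4-dihydroxy-5-iodophenyl)ethan-1-one | CC(=O)c1cc(I)c(O)cc1O
F4 | step 9 | 1-{6-hydroxy-2-[(2S,4R)-4-(7-methoxy-2,2-dimethyl-2H-chromen-6-yl)-4-(triethylsilyloxy)pentan-2-yl]-1-benzofuran-5-yl}ethan-1-one | COc1cc2OC(C)(C)C=Cc2cc1[C@](C)(O[Si](CC)(CC)CC)C[C@H](C)c1cc2cc(C(C)=O)c(O)cc2o1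
F5 | step 4 | (1S)-1-(7-methoxy-2,2-dimethyl-2H-chromen-6-yl)ethan-1-ol | COc1cc2OC(C)(C)C=Cc2cc1[C@H](C)O
F6 | step 4 | (1S)-1-(7-methoxy-2,2-dimethyl-2H-chromen-6-yl)ethyl N,N-diisopropylcarbamate | COc1cc2OC(C)(C)C=Cc2cc1[C@H](C)OC(=O)N(C(C)C)C(C)C
F7 | step 4 | 2-(prop-1-en-2-yl)furan | CC(=C)c1ccco1
F8 | step 4 | 2-[(2S)-2-(furan-2-yl)propyl]-4,4,5,5-tetramethyl-1,3,2-dioxaborolane | CC1(C)OB(C[C@H](C)c2ccco2)OC1(C)C
F9 | step 4 | 2-[(2S,4S)-4-(furan-2-yl)-2-(7-methoxy-2,2-dimethyl-2H-chromen-6-yl)pentan-2-yl]-4,4,5,5-tetramethyl-1,3,2-dioxaborolane | COc1cc2OC(C)(C)C=Cc2cc1[C@](C)(B1OC(C)(C)C(C)(C)O1)C[C@H](C)c1ccco1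
F10 | step 4 | (2R,4S)-4-(furan-2-yl)-2-(7-methoxy-2,2-dimethyl-2H-chromen-6-yl)pentan-2-ol | COc1cc2OC(C)(C)C=Cc2cc1[C@](C)(O)C[C@H](C)c1ccco1
F11 | step 2 | 2-[(2S)-2-(7-methoxy-2,2-dimethyl-2H-chromen-6-yl)pent-4-en-2-yl]-4,4,5,5-tetramethyl-1,3,2-dioxaborolane | COc1cc2OC(C)(C)C=Cc2cc1[C@](C)(B1OC(C)(C)C(C)(C)O1)CC=C
F12 | step 6 | {[(2R,4S)-4-(5-bromofuran-2-yl)-2-(7-methoxy-2,2-dimethyl-2H-chromen-6-yl)pentan-2-yl]oxy}triethylsilane | COc1cc2OC(C)(C)C=Cc2cc1[C@](C)(O[Si](CC)(CC)CC)C[C@H](C)c1ccc(Br)o1
F13 | step 1 | 7-methoxy-2,2-dimethyl-3,4-dihydro-2H-chromene | COc1ccc2CCC(C)(C)Oc2c1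
F14 | step 1 | 1-(7-methoxy-2,2-dimethyl-3,4-dihydro-2H-chromen-6-yl)ethan-1-one | COc1cc2OC(C)(C)CCc2cc1C(C)=O
A1 | alternative 1 | 2-[(2S)-2-(7-methoxy-2,2-dimethyl-2H-chromen-6-yl)-4-{5-(2-methyl-1,3-dioxolan-2-yl)-6-[(triisopropylsilyl)oxy]-1-benzofuran-2-yl}pent-4-en-2-yl]-4,4,5,5-tetramethyl-1,3,2-dioxaborolane | COc1cc2OC(C)(C)C=Cc2cc1[C@](C)(B3OC(C)(C)C(C)(C)O3)CC(=C)c1cc2cc(C3(C)OCCO3)c(O[Si](C(C)C)(C(C)C)C(C)C)cc2o1
A2 | alternative 1 | (7-methoxy-2,2-dimethyl-2H-chromen-6-yl)lithium | COc1cc2OC(C)(C)C=Cc2cc1[Li]
A3 | alternative 1 | 4,4,5,5-tetramethyl-2-(prop-1-en-2-yl)-1,3,2-dioxaborolane | CC(=C)B1OC(C)(C)C(C)(C)O1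
A4 | alternative 1 | 1-{5-(2-methyl-1,3-dioxolan-2-yl)-6-[(triisopropylsilyl)oxy]-1-benzofuran-2-yl}ethenyl trifluoromethanesulfonate | C=C(OS(=O)(=O)C(F)(F)F)c1cc2cc(C3(C)OCCO3)c(O[Si](C(C)C)(C(C)C)C(C)C)cc2o1
A5 | alternative 2 | (3S,5R)-5-(iodomethyl)-5-(7-methoxy-2,2-dimethyl-2H-chromen-6-yl)-3-methyloxolan-2-one | COc1cc2OC(C)(C)C=Cc2cc1[C@@]1(CI)C[C@H](C)C(=O)O1
A6 | alternative 2 | (2S)-4-(7-methoxy-2,2-dimethyl-2H-chromen-6-yl)-2-methylpent-4-enoic acid | COc1cc2OC(C)(C)C=Cc2cc1C(=C)C[C@H](C)C(O)=O
A7 | alternative 3 | 1-{6-hydroxy-2-[(2S,4R)-4-(7-methoxy-2,2-dimethyl-2H-chromen-6-yl)-4-(triethylsilyloxy)pentan-2-yl]-1-benzofuran-5-yl}ethan-1-one | COc1cc2OC(C)(C)C=Cc2cc1[C@](C)(O[Si](CC)(CC)CC)C[C@H](C)c1cc2cc(C(C)=O)c(O)cc2o1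
A8 | alternative 3 | {5-acetyl-4-hydroxy-2-[(2S,4R)-4-(7-methoxy-2,2-dimethyl-2H-chromen-6-yl)-2-methyl-4-(triethylsilyloxy)pentanoyloxy]benzyl}triphenylphosphonium bromide | COc1cc2OC(C)(C)C=Cc2cc1[C@](C)(O[Si](CC)(CC)CC)C[C@H](C)C(=O)Oc1cc(O)c(C(C)=O)cc1C[P+](c1ccccc1)(c1ccccc1)c1ccccc1.[Br-]
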